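## Retrosynthetic overview

1. Both δ-lactones are closed last by oxidative lactonization of two 1,5-diols; both (Z,Z)-diene tails come from one double Wittig reaction, and the E-C9=C10 alkene from a Julia–Kocienski olefination with a cyclopropyl aldehyde.
2. The tetrahydrofuran is the ring of chiral-pool (S)-5-(hydroxymethyl)butenolide: the lactone carbonyl (C12) is allylated and reduced, and C12′ is set by chelation-controlled allylation.
3. Key disconnection C9′–C10′: the 2-lithio-1,3-dithiane of the cyclopropyl aldehyde (an acyl anion equivalent) adds to the butenolide β-carbon, and the enolate is trapped with formaldehyde (C10) in the same flask.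
4. The cyclopropyl building block (used twice) comes from 3,3-diethoxypropyne and δ-valerolactone by ynone transfer hydrogenation, trans-reduction and hydroxyl-directed Simmons–Smith reaction.
5. Ring order: cyclopropane (step 4), then tetrahydrofuran (butenolide ring carried through steps 9–11), then both δ-lactones together (step 24).

Labels: each C20 half is numbered from its lactone carbonyl; the unprimed half (C1–C20) holds the C9=C10 alkene, the primed half (C1′–C20′) holds the C9′ and C12′ carbinols; the tetrahydrofuran is O–C11′–C10′–C11–C12.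
Assumption: common reagents (silyl triflates, PPh3, organometallic reagents, the CBS catalyst and the like) are bought; only compounds on the carbon path are numbered.

## Route

Step 1
Reactants: 1 3,3-diethoxyprop-1-yne; 2 δ-valerolactone (oxan-2-one)
Product: 4 8,8-diethoxy-1-hydroxyoct-6-yn-5-one, via lithium acetylide 3 (not isolated)
Conditions: n-BuLi, THF, −78 °C; then 2, −78 °C, 1 h; AcOH quench
Reagents that add atoms: none
Why: Acetylide acylation by lactone ring opening, in which the tetrahedral lithium hemiketalate is stable at −78 °C so that only one acetylide adds and the hydroxy ynone is released on quench.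

Step 2
Reactants: 4 8,8-diethoxy-1-hydroxyoct-6-yn-5-one
Product: 5 (5R)-8,8-diethoxyoct-6-yne-1,5-diol
Conditions: RuCl[(R,R)-TsDPEN](p-cymene) (1 mol%), KOH (2 mol%), i-PrOH, 25 °C
Reagents that add atoms: none
Why: Noyori asymmetric transfer hydrogenation of an ynone, where the alkynyl group takes the place of the aryl group in the catalyst pocket so that the (R,R)-ligand gives the 5R carbinol.

Step 3
Reactants: 5 (5R)-8,8-diethoxyoct-6-yne-1,5-diol
Product: 6 (5R,6E)-8,8-diethoxyoct-6-ene-1,5-diol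
Conditions: LiAlH4, THF, 0 °C to rt; H2O/NaOH work-up
Reagents that add atoms: none
Why: Alkoxide-directed trans-hydroalumination of a propargylic alcohol gives only the E-alkene and leaves the acetal untouched.

Step 4
Reactants: 6 (5R,6E)-8,8-diethoxyoct-6-ene-1,5-diol
Product: 7 (1R)-1-[(1R,2R)-2-(diethoxymethyl)cyclopropyl]pentane-1,5-diol
Conditions: Et2Zn (5 equiv), CH2I2 (5 equiv), CH2Cl2, −10 to 0 °C
Reagents that add atoms: diiodomethane (ICI)
Why: Furukawa-type Simmons–Smith cyclopropanation directed by the zinc alkoxide of the C5 hydroxyl in the conformer with C5–H in the alkene plane (least allylic 1,3-strain), which delivers CH2 syn to oxygen, sets C6 and C8 and keeps the trans ring of the E-alkene.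

Step 5
Reactants: 7 (1R)-1-[(1R,2R)-2-(diethoxymethyl)cyclopropyl]pentane-1,5-diol
Product: 8 (1R,2R)-1-(diethoxymethyl)-2-[(1R)-1,5-bis(triisopropylsilyloxy)pentyl]cyclopropane
Conditions: i-Pr3SiOTf (2.5 equiv), 2,6-lutidine, CH2Cl2, 0 °C to rt
Reagents that add atoms: triisopropylsilyl triflate (CC(C)[Si](C(C)C)(C(C)C)OS(=O)(=O)C(F)(F)F)
Why: Silyl triflate silylation protects both hydroxyls as base-, organolithium- and mild-acid-stable TIPS ethers.

Step 6
Reactants: 8 (1R,2R)-1-(diethoxymethyl)-2-[(1R)-1,5-bis(triisopropylsilyloxy)pentyl]cyclopropane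
Product: 9 2-{(1R,2R)-2-[(1R)-1,5-bis(triisopropylsilyloxy)pentyl]cyclopropyl}-1,3-dithiane
Conditions: HS(CH2)3SH (1.2 equiv), BF3·OEt2 (0.2 equiv), CH2Cl2, −20 to 0 °C
Reagents that add atoms: propane-1,3-dithiol (SCCCS)
Why: Lewis-acid transthioacetalization, in which the cyclopropyl-stabilised oxocarbenium and thionium ions do not ring-open and the TIPS ethers survive catalytic BF3.

Step 7
Reactants: 8 (1R,2R)-1-(diethoxymethyl)-2-[(1R)-1,5-bis(triisopropylsilyloxy)pentyl]cyclopropane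
Product: 10 (1R,2R)-2-[(1R)-1,5-bis(triisopropylsilyloxy)pentyl]cyclopropane-1-carbaldehyde
Conditions: PPTS (0.1 equiv), acetone/H2O (10:1), 45 °C
Reagents that add atoms: water (O)
Why: Mild acetal hydrolysis, which keeps the TIPS ethers and the thermodynamically preferred trans-cyclopropane.

Step 8
Reactants: 11 (5S)-5-(hydroxymethyl)furan-2(5H)-one
Product: 12 (5S)-5-[(triethylsilyloxy)methyl]furan-2(5H)-one
Conditions: Et3SiCl, imidazole, CH2Cl2, 0 °C
Reagents that add atoms: chlorotriethylsilane (CC[Si](Cl)(CC)CC)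
Why: Silylation of the primary alcohol gives a group that shields one face of the butenolide and can later be oxidised directly to the aldehyde.

Step 9
Reactants: 9 2-{(1R,2R)-2-[(1R)-1,5-bis(triisopropylsilyloxy)pentyl]cyclopropyl}-1,3-dithiane; 12 (5S)-5-[(triethylsilyloxy)methyl]furan-2(5H)-one
Product: 15 (3R,4S,5S)-3-(hydroxymethyl)-4-[2-(cyclopropyl unit of 9)-1,3-dithian-2-yl]-5-[(triethylsilyloxy)methyl]oxolan-2-one, via 2-lithiodithiane 13 (not isolated), via lithium enolate 14 (not isolated)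
Conditions: n-BuLi, THF, −30 °C, 2 h; HMPA, then 12, −78 °C, 1 h; CH2O (gas), −78 to −40 °C; AcOH quench
Reagents that add atoms: formaldehyde (C=O), from cracked paraformaldehyde
Why: Corey–Seebach acyl anion equivalent in a tandem Michael addition–aldol, where the dithiane anion adds to C10′ anti to the C11′ substituent and formaldehyde traps the lactone enolate anti to the new C10′ group, which sets the 10′,11′-trans and 10′,11-trans relationships.

Step 10
Reactants: 15 hydroxymethyl lactone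
Product: 16 lactol (C12 carries OH and allyl; anomer mixture)
Conditions: CH2=CHCH2MgBr (2.5 equiv), THF, −78 °C, 30 min; H2O quench
Reagents that add atoms: allylmagnesium bromide (C=CC[Mg]Br)
Why: Grignard mono-addition to a γ-lactone, which stops at the magnesium hemiketalate at −78 °C after the first equivalent has deprotonated the hydroxyl.

Step 11
Reactants: 16 lactol
Product: 17 all-trans tetrahydrofuran alcohol (C12 allyl; C11 CH2OH; C10′ dithianyl; C11′ CH2OSiEt3)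
Conditions: Et3SiH (5 equiv), BF3·OEt2 (3 equiv), CH2Cl2, −78 °C
Reagents that add atoms: none
Why: Kishi-type ionic reduction of the hemiketal, in which hydride attacks the five-membered oxocarbenium ion on the inside face of its envelope (Woerpel model), anti to the bulky C10′ group, so that the C12 allyl group ends trans to C11.

Step 12
Reactants: 17 all-trans tetrahydrofuran alcohol
Product: 18 thioether (C10 carries S-(1-phenyl-1H-tetrazol-5-yl))
Conditions: 1-phenyl-1H-tetrazole-5-thiol, PPh3, DIAD, THF, 0 °C to rt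
Reagents that add atoms: 1-phenyl-1H-tetrazole-5-thiol (Sc1nnnn1-c1ccccc1)
Why: Mitsunobu thioetherification of the only free (primary) hydroxyl installs the future Julia–Kocienski sulfur group.

Step 13
Reactants: 18 thioether
Product: 19 aldehyde (C12′ is CHO on C11′)
Conditions: (COCl)2, DMSO, CH2Cl2, −78 to −30 °C; Et3N, −78 to 0 °C
Reagents that add atoms: none
Why: Swern oxidation of a primary triethylsilyl ether, which is cleaved in situ and oxidised directly to the aldehyde while TIPS ethers, dithiane and thioether are untouched.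

Step 14
Reactants: 19 aldehyde
Product: 20 homoallylic alcohol (12′S; threo to C11′)
Conditions: Bu3SnCH2CH=CH2 (1.5 equiv), MgBr2·OEt2 (3 equiv), CH2Cl2, −78 to −20 °C
Reagents that add atoms: allyltributylstannane (C=CC[Sn](CCCC)(CCCC)CCCC)
Why: Keck chelation-controlled allylation, in which magnesium bridges the ring oxygen and the aldehyde oxygen (Cram chelate) and the stannane attacks the open face to give the threo 12′S carbinol.

Step 15
Reactants: 20 homoallylic alcohol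
Product: 21 cyclopropyl ketone (C9′ is C=O)
Conditions: MeI (20 equiv), CaCO3 (5 equiv), MeCN/H2O (9:1), 45 °C
Reagents that add atoms: water (O)
Why: S-alkylative dithiane hydrolysis under near-neutral conditions that spare the terminal alkenes, the electron-poor thioether, the silyl ethers and the epimerisable C10′ centre.

Step 16
Reactants: 21 cyclopropyl ketone
Product: 22 diol (C9′ carbinol configured as in the target)
Conditions: 2-methyl-CBS-oxazaborolidine (0.5 equiv; enantiomer chosen for the 9′R carbinol), catecholborane (3 equiv), toluene, −78 to −40 °C; MeOH, then aqueous NaOH work-up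
Reagents that add atoms: none
Why: Corey–Bakshi–Shibata reduction with the branched ring carbon C10′ as the large group and cyclopropyl as the small group, so that the appropriate catalyst enantiomer gives the 9′R carbinol, while catecholborane does not hydroborate the terminal alkenes.

Step 17
Reactants: 22 diol
Product: 23 bis(tert-butyldimethylsilyl) ether of 22
Conditions: t-BuMe2SiOTf (3 equiv), 2,6-lutidine, CH2Cl2, −20 to 0 °C
Reagents that add atoms: tert-butyldimethylsilyl triflate (CC(C)(C)[Si](C)(C)OS(=O)(=O)C(F)(F)F)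
Why: Silyl triflate silylation protects both secondary carbinols for the basic Wittig and Julia steps.

Step 18
Reactants: 23 bis(tert-butyldimethylsilyl) ether
Product: 25 dialdehyde (C14 and C14′ are CHO), via bis-ozonide 24 (not isolated)
Conditions: O3, CH2Cl2, −78 °C (Sudan Red 7B end-point); PPh3, −78 °C to rt
Reagents that add atoms: ozone ([O-][O+]=O)
Why: Ozonolysis with reductive work-up, in which the two monosubstituted alkenes react far faster than the electron-poor tetrazolyl thioether and the dye marks the end-point.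

Step 19
Reactants: 26 (3Z)-hex-3-en-1-ol
Product: 28 [(3Z)-hex-3-en-1-yl]triphenylphosphonium iodide, via hexenyl iodide 27 (not isolated)
Conditions: PPh3 (2.2 equiv), I2 (1.1 equiv), 2,6-lutidine (1.2 equiv), MeCN, 0 °C to rt; then reflux, 24 h
Reagents that add atoms: triphenylphosphine (c1ccc(cc1)P(c1ccccc1)c1ccccc1); iodine (II)
Why: Appel iodination followed in the same flask by SN2 quaternisation with the second equivalent of phosphine, which leaves the Z-alkene unchanged.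

Step 20
Reactants: 25 dialdehyde; 28 [(3Z)-hex-3-en-1-yl]triphenylphosphonium iodide
Product: 30 bis-(Z,Z)-diene thioether, via phosphorus ylide 29 (not isolated)
Conditions: 28 (2.6 equiv), NaN(SiMe3)2 (2.5 equiv), THF, −78 to 0 °C; then 25, −78 °C to rt
Reagents that add atoms: none
Why: Double Wittig olefination with a non-stabilised ylide under lithium-free conditions gives both new Z-alkenes (C14=C15 and C14′=C15′) through kinetically formed cis-oxaphosphetanes.

Step 21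
Reactants: 30 bis-(Z,Z)-diene thioether
Product: 31 sulfone of 30
Conditions: (NH4)6Mo7O24·4H2O (0.2 equiv), 30% H2O2, EtOH, 0 °C to rt
Reagents that add atoms: hydrogen peroxide (OO)
Why: Molybdate-catalysed peroxide oxidation takes the sulfide to the sulfone and is chemoselective over isolated alkenes.

Step 22
Reactants: 31 sulfone; 10 (1R,2R)-2-[(1R)-1,5-bis(triisopropylsilyloxy)pentyl]cyclopropane-1-carbaldehyde
Product: 33 fully silylated C40 skeleton with the E-C9=C10 alkene, via potassium sulfonyl carbanion 32 (not isolated)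
Conditions: KN(SiMe3)2 (1.1 equiv), DME, −60 °C, 20 min; then 10, −60 °C to rt
Reagents that add atoms: none
Why: Julia–Kocienski olefination, in which the potassium sulfonyl anion and the α-branched aldehyde combine through an open transition state and Smiles rearrangement with loss of SO2 gives the E-alkene.

Step 23
Reactants: 33 fully silylated C40 skeleton
Product: 34 hexaol (free C1, C5, C1′, C5′, C9′ and C12′ hydroxyls)
Conditions: Bu4NF (12 equiv), THF, 25 to 40 °C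
Reagents that add atoms: none
Why: Fluoride-mediated global desilylation is safe because no base-sensitive lactone is present yet.

Step 24
Reactants: 34 hexaol
Product: 36 target CNP0273074.2, via bis-lactol 35 (not isolated)
Conditions: TEMPO (0.3 equiv), PhI(OAc)2 (5 equiv), CH2Cl2, 25 °C
Reagents that add atoms: none
Why: Oxoammonium-mediated oxidative lactonization, which is selective for primary over secondary alcohols, so each 5-hydroxy aldehyde closes to its lactol and is oxidised on to the δ-lactone while the C9′ and C12′ carbinols remain.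

## Compound list

1 | 3,3-diethoxyprop-1-yne | C#CC(OCC)OCC | starting material
2 | δ-valerolactone (oxan-2-one) | O=C1CCCCO1 | starting material
3 | lithium 3,3-diethoxyprop-1-yn-1-ide | [Li]C#CC(OCC)OCC | intermediate
4 | 8,8-diethoxy-1-hydroxyoct-6-yn-5-one | OCCCCC(=O)C#CC(OCC)OCC | intermediate
5 | (5R)-8,8-diethoxyoct-6-yne-1,5-diol | CCOC(OCC)C#C[C@H](O)CCCCO | intermediate
6 | (5R,6E)-8,8-diethoxyoct-6-ene-1,5-diol | CCOC(OCC)/C=C/[C@H](O)CCCCO | intermediate
7 | (1R)-1-[(1R,2R)-2-(diethoxymethyl)cyclopropyl]pentane-1,5-diol | CCOC(OCC)[C@@H]1C[C@H]1[C@H](O)CCCCO | intermediate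
8 | (1R,2R)-1-(diethoxymethyl)-2-[(1R)-1,5-bis(triisopropylsilyloxy)pentyl]cyclopropane | CCOC(OCC)[C@@H]1C[C@H]1[C@H](O[Si](C(C)C)(C(C)C)C(C)C)CCCCO[Si](C(C)C)(C(C)C)C(C)C | intermediate
9 | 2-{(1R,2R)-2-[(1R)-1,5-bis(triisopropylsilyloxy)pentyl]cyclopropyl}-1,3-dithiane | C1CSC(SC1)[C@@H]1C[C@H]1[C@H](O[Si](C(C)C)(C(C)C)C(C)C)CCCCO[Si](C(C)C)(C(C)C)C(C)C | intermediate
10 | (1R,2R)-2-[(1R)-1,5-bis(triisopropylsilyloxy)pentyl]cyclopropane-1-carbaldehyde | O=C[C@@H]1C[C@H]1[C@H](O[Si](C(C)C)(C(C)C)C(C)C)CCCCO[Si](C(C)C)(C(C)C)C(C)C | intermediate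
11 | (5S)-5-(hydroxymethyl)furan-2(5H)-one | OC[C@H]1OC(=O)C=C1 | starting material
12 | (5S)-5-[(triethylsilyloxy)methyl]furan-2(5H)-one | CC[Si](CC)(CC)OC[C@H]1OC(=O)C=C1 | intermediate
13 | 2-lithio derivative of dithiane 9 | [Li]C1(SCCCS1)[C@@H]2C[C@H]2[C@H](O[Si](C(C)C)(C(C)C)C(C)C)CCCCO[Si](C(C)C)(C(C)C)C(C)C | intermediate
14 | lithium enolate of the C12 lactone (C10′ dithianyl trans to C11′ CH2OSiEt3) | CC[Si](CC)(CC)OC[C@H]1OC(O[Li])=C[C@@H]1C2(SCCCS2)[C@@H]3C[C@H]3[C@H](O[Si](C(C)C)(C(C)C)C(C)C)CCCCO[Si](C(C)C)(C(C)C)C(C)C | intermediate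
15 | (3R,4S,5S)-3-(hydroxymethyl)-4-[2-(cyclopropyl unit of 9)-1,3-dithian-2-yl]-5-[(triethylsilyloxy)methyl]oxolan-2-one | CC[Si](CC)(CC)OC[C@H]1OC(=O)[C@@H](CO)[C@@H]1C2(SCCCS2)[C@@H]3C[C@H]3[C@H](O[Si](C(C)C)(C(C)C)C(C)C)CCCCO[Si](C(C)C)(C(C)C)C(C)C | intermediate
16 | lactol: 15 with C12 carrying OH and allyl (anomer mixture) | CC[Si](CC)(CC)OC[C@H]1OC(O)(CC=C)[C@@H](CO)[C@@H]1C2(SCCCS2)[C@@H]3C[C@H]3[C@H](O[Si](C(C)C)(C(C)C)C(C)C)CCCCO[Si](C(C)C)(C(C)C)C(C)C | intermediate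
17 | all-trans tetrahydrofuran alcohol (C12 allyl; C11 CH2OH; C10′ dithianyl; C11′ CH2OSiEt3) | CC[Si](CC)(CC)OC[C@H]1O[C@H](CC=C)[C@@H](CO)[C@@H]1C2(SCCCS2)[C@@H]3C[C@H]3[C@H](O[Si](C(C)C)(C(C)C)C(C)C)CCCCO[Si](C(C)C)(C(C)C)C(C)C | intermediate
18 | thioether: 17 with C10 carrying S-(1-phenyl-1H-tetrazol-5-yl) | CC[Si](CC)(CC)OC[C@H]1O[C@H](CC=C)[C@@H](CSc4nnnn4-c5ccccc5)[C@@H]1C2(SCCCS2)[C@@H]3C[C@H]3[C@H](O[Si](C(C)C)(C(C)C)C(C)C)CCCCO[Si](C(C)C)(C(C)C)C(C)C | intermediate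
19 | aldehyde: 18 with C12′ as CHO | O=C[C@H]1O[C@H](CC=C)[C@@H](CSc4nnnn4-c5ccccc5)[C@@H]1C2(SCCCS2)[C@@H]3C[C@H]3[C@H](O[Si](C(C)C)(C(C)C)C(C)C)CCCCO[Si](C(C)C)(C(C)C)C(C)C | intermediate
20 | homoallylic alcohol (12′S, threo to C11′) | C=CC[C@H](O)[C@H]1O[C@H](CC=C)[C@@H](CSc4nnnn4-c5ccccc5)[C@@H]1C2(SCCCS2)[C@@H]3C[C@H]3[C@H](O[Si](C(C)C)(C(C)C)C(C)C)CCCCO[Si](C(C)C)(C(C)C)C(C)C | intermediate
21 | cyclopropyl ketone: 20 with C9′ as C=O | C=CC[C@H](O)[C@H]1O[C@H](CC=C)[C@@H](CSc4nnnn4-c5ccccc5)[C@@H]1C(=O)[C@@H]3C[C@H]3[C@H](O[Si](C(C)C)(C(C)C)C(C)C)CCCCO[Si](C(C)C)(C(C)C)C(C)C | intermediate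
22 | diol: C9′ and C12′ carbinols configured as in the target | C=CC[C@H](O)[C@H]1O[C@H](CC=C)[C@@H](CSc4nnnn4-c5ccccc5)[C@@H]1[C@H](O)[C@@H]3C[C@H]3[C@H](O[Si](C(C)C)(C(C)C)C(C)C)CCCCO[Si](C(C)C)(C(C)C)C(C)C | intermediate
23 | bis(tert-butyldimethylsilyl) ether of 22 | C=CC[C@H](O[Si](C)(C)C(C)(C)C)[C@H]1O[C@H](CC=C)[C@@H](CSc4nnnn4-c5ccccc5)[C@@H]1[C@H](O[Si](C)(C)C(C)(C)C)[C@@H]3C[C@H]3[C@H](O[Si](C(C)C)(C(C)C)C(C)C)CCCCO[Si](C(C)C)(C(C)C)C(C)C | intermediate
24 | bis-ozonide of 23 (two 1,2,4-trioxolanes) | C1OC(OO1)C[C@H](O[Si](C)(C)C(C)(C)C)[C@H]2O[C@H](CC6OCOO6)[C@@H](CSc4nnnn4-c5ccccc5)[C@@H]2[C@H](O[Si](C)(C)C(C)(C)C)[C@@H]3C[C@H]3[C@H](O[Si](C(C)C)(C(C)C)C(C)C)CCCCO[Si](C(C)C)(C(C)C)C(C)C | intermediate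
25 | dialdehyde (C14 and C14′ CHO) | O=CC[C@H](O[Si](C)(C)C(C)(C)C)[C@H]1O[C@H](CC=O)[C@@H](CSc4nnnn4-c5ccccc5)[C@@H]1[C@H](O[Si](C)(C)C(C)(C)C)[C@@H]3C[C@H]3[C@H](O[Si](C(C)C)(C(C)C)C(C)C)CCCCO[Si](C(C)C)(C(C)C)C(C)C | intermediate
26 | (3Z)-hex-3-en-1-ol | CC/C=C\CCO | starting material
27 | (3Z)-1-iodohex-3-ene | CC/C=C\CCI | intermediate
28 | [(3Z)-hex-3-en-1-yl]triphenylphosphonium iodide | CC/C=C\CC[P+](c1ccccc1)(c1ccccc1)c1ccccc1.[I-] | intermediate
29 | [(3Z)-hex-3-en-1-ylidene]triphenylphosphorane | CC/C=C\CC=P(c1ccccc1)(c1ccccc1)c1ccccc1 | intermediate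
30 | bis-(Z,Z)-diene thioether | CC/C=C\C/C=C\C[C@H](O[Si](C)(C)C(C)(C)C)[C@H]1O[C@H](C/C=C\C/C=C\CC)[C@@H](CSc4nnnn4-c5ccccc5)[C@@H]1[C@H](O[Si](C)(C)C(C)(C)C)[C@@H]3C[C@H]3[C@H](O[Si](C(C)C)(C(C)C)C(C)C)CCCCO[Si](C(C)C)(C(C)C)C(C)C | intermediate
31 | sulfone of 30 | CC/C=C\C/C=C\C[C@H](O[Si](C)(C)C(C)(C)C)[C@H]1O[C@H](C/C=C\C/C=C\CC)[C@@H](CS(=O)(=O)c4nnnn4-c5ccccc5)[C@@H]1[C@H](O[Si](C)(C)C(C)(C)C)[C@@H]3C[C@H]3[C@H](O[Si](C(C)C)(C(C)C)C(C)C)CCCCO[Si](C(C)C)(C(C)C)C(C)C | intermediate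
32 | potassium salt of the C10 carbanion of 31 | CC/C=C\C/C=C\C[C@H](O[Si](C)(C)C(C)(C)C)[C@H]1O[C@H](C/C=C\C/C=C\CC)[C@@H]([CH]([K])S(=O)(=O)c4nnnn4-c5ccccc5)[C@@H]1[C@H](O[Si](C)(C)C(C)(C)C)[C@@H]3C[C@H]3[C@H](O[Si](C(C)C)(C(C)C)C(C)C)CCCCO[Si](C(C)C)(C(C)C)C(C)C | intermediate
33 | fully silylated C40 skeleton with E-C9=C10 | CC/C=C\C/C=C\C[C@H](O[Si](C)(C)C(C)(C)C)[C@H]1O[C@H](C/C=C\C/C=C\CC)[C@@H](/C=C/[C@@H]2C[C@H]2[C@H](O[Si](C(C)C)(C(C)C)C(C)C)CCCCO[Si](C(C)C)(C(C)C)C(C)C)[C@@H]1[C@H](O[Si](C)(C)C(C)(C)C)[C@@H]3C[C@H]3[C@H](O[Si](C(C)C)(C(C)C)C(C)C)CCCCO[Si](C(C)C)(C(C)C)C(C)C | intermediate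
34 | hexaol | CC/C=C\C/C=C\C[C@H](O)[C@H]1O[C@H](C/C=C\C/C=C\CC)[C@@H](/C=C/[C@@H]2C[C@H]2[C@H](O)CCCCO)[C@@H]1[C@H](O)[C@@H]3C[C@H]3[C@H](O)CCCCO | intermediate
35 | bis-lactol | CC/C=C\C/C=C\C[C@H](O)[C@H]1O[C@H](C/C=C\C/C=C\CC)[C@@H](/C=C/[C@@H]2C[C@H]2[C@H]2CCCC(O)O2)[C@@H]1[C@H](O)[C@@H]1C[C@H]1[C@H]1CCCC(O)O1 | intermediate
36 | CNP0273074.2 | CC/C=C\C/C=C\C[C@H](O)[C@H]1O[C@H](C/C=C\C/C=C\CC)[C@@H](/C=C/[C@@H]2C[C@H]2[C@H]2CCCC(=O)O2)[C@@H]1[C@H](O)[C@@H]1C[C@H]1[C@H]1CCCC(=O)O1 | target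

## Step count and risks

Total: 24 steps. Longest linear sequence: 21 steps (steps 1–6, 9–18, 20–24).

Most likely to fail, first: step 9. The hindered cyclopropyl dithiane anion may add 1,2 or deprotonate the butenolide instead of adding 1,4. The fallback sets out from aldehyde 10 and butenolide 12. A decatungstate-photocatalysed hydroacylation ((Bu4N)4[W10O32], 365 nm, MeCN) adds the nucleophilic acyl radical of 10 to C10′ anti to the C11′ substituent and gives the β-acyl lactone F1. Thioketalisation (HS(CH2)3SH, Zn(OTf)2, CH2Cl2) then gives the dithiane lactone F2. LiN(i-Pr)2 at −78 °C converts F2 into enolate 14, which is hydroxymethylated as in step 9, so the route is rejoined at 14 and 15.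

Second: step 16. The substrate's own facial bias at C9′ is hard to predict and may oppose the catalyst. The fallback sets out from ketone 21. t-BuMe2SiOTf gives the C12′ silyl ether ketone F3, and LiBH(s-Bu)3 reduces it under substrate control to the 9′-epimeric alcohol F4. Mitsunobu esterification (4-nitrobenzoic acid, PPh3, DIAD) inverts C9′ to the 4-nitrobenzoate F5, and K2CO3/MeOH frees the C9′ alcohol F6 with the target configuration. Silylation as in step 17 returns to 23.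

Third: step 18. Ozone may also oxidise the thioether. The fallback sets out from 23 and changes the order of events. Sulfur is first taken to the ozone-inert sulfone F7 with H2O2 and (NH4)6Mo7O24·4H2O. Ozonolysis then passes through the sulfone bis-ozonide F8 to the sulfone dialdehyde F9. A Wittig reaction with ylide 29 at −78 °C, where carbonyl addition outruns proton transfer from the hindered sulfone, gives 31 directly. The route is rejoined at 31, and steps 18, 20 and 21 are replaced.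

## Further compounds

F1 | step 9 | β-acyl lactone: (4S,5S)-4-(cyclopropylcarbonyl unit from 10)-5-[(triethylsilyloxy)methyl]oxolan-2-one, 4,5-trans | CC[Si](CC)(CC)OC[C@H]1OC(=O)C[C@@H]1C(=O)[C@@H]3C[C@H]3[C@H](O[Si](C(C)C)(C(C)C)C(C)C)CCCCO[Si](C(C)C)(C(C)C)C(C)C
F2 | step 9 | dithiane lactone: 15 without the C11 hydroxymethyl group | CC[Si](CC)(CC)OC[C@H]1OC(=O)C[C@@H]1C2(SCCCS2)[C@@H]3C[C@H]3[C@H](O[Si](C(C)C)(C(C)C)C(C)C)CCCCO[Si](C(C)C)(C(C)C)C(C)C
F3 | step 16 | C12′ tert-butyldimethylsilyl ether of ketone 21 | C=CC[C@H](O[Si](C)(C)C(C)(C)C)[C@H]1O[C@H](CC=C)[C@@H](CSc4nnnn4-c5ccccc5)[C@@H]1C(=O)[C@@H]3C[C@H]3[C@H](O[Si](C(C)C)(C(C)C)C(C)C)CCCCO[Si](C(C)C)(C(C)C)C(C)C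
F4 | step 16 | 9′-epimeric alcohol (C12′ silyl ether) | C=CC[C@H](O[Si](C)(C)C(C)(C)C)[C@H]1O[C@H](CC=C)[C@@H](CSc4nnnn4-c5ccccc5)[C@@H]1[C@@H](O)[C@@H]3C[C@H]3[C@H](O[Si](C(C)C)(C(C)C)C(C)C)CCCCO[Si](C(C)C)(C(C)C)C(C)C
F5 | step 16 | C9′ 4-nitrobenzoate with the target configuration | C=CC[C@H](O[Si](C)(C)C(C)(C)C)[C@H]1O[C@H](CC=C)[C@@H](CSc4nnnn4-c5ccccc5)[C@@H]1[C@H](OC(=O)c6ccc(cc6)[N+](=O)[O-])[C@@H]3C[C@H]3[C@H](O[Si](C(C)C)(C(C)C)C(C)C)CCCCO[Si](C(C)C)(C(C)C)C(C)C
F6 | step 16 | C9′ alcohol with the target configuration (C12′ silyl ether) | C=CC[C@H](O[Si](C)(C)C(C)(C)C)[C@H]1O[C@H](CC=C)[C@@H](CSc4nnnn4-c5ccccc5)[C@@H]1[C@H](O)[C@@H]3C[C@H]3[C@H](O[Si](C(C)C)(C(C)C)C(C)C)CCCCO[Si](C(C)C)(C(C)C)C(C)C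
F7 | step 18 | sulfone of 23 | C=CC[C@H](O[Si](C)(C)C(C)(C)C)[C@H]1O[C@H](CC=C)[C@@H](CS(=O)(=O)c4nnnn4-c5ccccc5)[C@@H]1[C@H](O[Si](C)(C)C(C)(C)C)[C@@H]3C[C@H]3[C@H](O[Si](C(C)C)(C(C)C)C(C)C)CCCCO[Si](C(C)C)(C(C)C)C(C)C
F8 | step 18 | sulfone bis-ozonide | C1OC(OO1)C[C@H](O[Si](C)(C)C(C)(C)C)[C@H]2O[C@H](CC6OCOO6)[C@@H](CS(=O)(=O)c4nnnn4-c5ccccc5)[C@@H]2[C@H](O[Si](C)(C)C(C)(C)C)[C@@H]3C[C@H]3[C@H](O[Si](C(C)C)(C(C)C)C(C)C)CCCCO[Si](C(C)C)(C(C)C)C(C)C
F9 | step 18 | sulfone dialdehyde | O=CC[C@H](O[Si](C)(C)C(C)(C)C)[C@H]1O[C@H](CC=O)[C@@H](CS(=O)(=O)c4nnnn4-c5ccccc5)[C@@H]1[C@H](O[Si](C)(C)C(C)(C)C)[C@@H]3C[C@H]3[C@H](O[Si](C(C)C)(C(C)C)C(C)C)CCCCO[Si](C(C)C)(C(C)C)C(C)C
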